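## Retrosynthetic overview

1. Feature addressed: ring C is a 3-hydroxy-4-pyranone, the enol of a chromane-3,4-dione, so C3 and C4 are both carbonyl carbons. The route cuts the C3–C4 bond between these two electrophilic carbons.
2. Strategic reaction: carbene (NHC) umpolung of the C4 aldehyde on ring A, then intramolecular acylation by the C3 ester on the O1–C2 tether. This closes ring C at the flavonol oxidation level, with no oxidant near the 4'-O-prenyl alkene and no aurone channel for the 5-oxygenated A ring.
3. The cyclisation precursor is one Mitsunobu O1–C2 etherification away from a salicylaldehyde (ring A) and a mandelate (ring B, prenyl ether already in place).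
4. Ring A comes from 2,4,6-trihydroxybenzaldehyde. Its single free, formyl-chelated OH directs iodination/methoxylation to the neighbouring carbon (future C8) and then becomes O1, which locks the 8-OMe (not 6-OMe) pattern.
5. Ring order: A and B are bought, C is the only ring made (step 6), and the two MOM ethers at O5 and O7 come off last.

Key step: step 6

Remark: the target SMILES has no stereocentre and no stereogenic double bond, so the target is one achiral compound and no enantioselective step is needed. The only stereocentre on the way (the future C2 of the mandelate-derived intermediates) is carried as the racemate and is erased in the key step. Methyl (±)-4-hydroxymandelate is taken as a catalogue compound.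

## Route

Step 1
Reactants: 1 2,4,6-trihydroxybenzaldehyde
Product: 2 2-hydroxy-4,6-bis(methoxymethoxy)benzaldehyde
Conditions: MOMCl (2.2 equiv), i-Pr2NEt (3 equiv), CH2Cl2, 0 °C → rt
Reagents that add atoms: chloromethyl methyl ether (MOMCl), COCCl
Why: Williamson-type O-alkylation (MOM protection) should cap the 4-OH and one ortho-OH while the other ortho-OH stays hydrogen-bonded to the formyl group and free, and the mirror symmetry of 1 makes the two ortho-OH groups equivalent so only one bis-ether can form.

Step 2
Reactants: 2 2-hydroxy-4,6-bis(methoxymethoxy)benzaldehyde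
Product: 3 2-hydroxy-3-iodo-4,6-bis(methoxymethoxy)benzaldehyde
Conditions: NIS (1.0 equiv), DMF, 0 °C → rt, dark
Reagents that add atoms: N-iodosuccinimide (NIS), O=C1CCC(=O)N1I
Why: Electrophilic aromatic iodination should go ortho to the free chelated phenol (C3) and not to C5 between the two MOM ethers, as in the 3-halogenation of 2-hydroxy-4,6-dialkoxyaryl carbonyl compounds and the C6 halogenation of 5-hydroxy-7-alkoxyflavones.

Step 3
Reactants: 3 2-hydroxy-3-iodo-4,6-bis(methoxymethoxy)benzaldehyde
Product: 4 2-hydroxy-3-methoxy-4,6-bis(methoxymethoxy)benzaldehyde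
Conditions: NaOMe (25% in MeOH, 6 equiv), CuI (0.3 equiv), DMF, 100 °C; then aq. NH4Cl
Reagents that add atoms: sodium methoxide, C[O-].[Na+]
Why: Ullmann-type copper-catalysed methoxylation of an ortho-iodophenol, the reaction type that converts 5-halovanillins into syringaldehyde, should replace iodide by methoxide while the MOM acetals and the aldehyde survive the basic medium.

Step 4
Reactants: 5 methyl (±)-2-hydroxy-2-(4-hydroxyphenyl)acetate (methyl 4-hydroxymandelate)
Product: 6 methyl (±)-2-hydroxy-2-[4-(3-methylbut-2-en-1-yloxy)phenyl]acetate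
Conditions: prenyl bromide (1.1 equiv), K2CO3 (1.5 equiv), acetone, reflux
Reagents that add atoms: prenyl bromide (1-bromo-3-methylbut-2-ene), CC(C)=CCBr
Why: Williamson ether synthesis should be selective for the phenol, because carbonate deprotonates the phenol but not the α-hydroxy ester.

Step 5
Reactants: 4 2-hydroxy-3-methoxy-4,6-bis(methoxymethoxy)benzaldehyde; 6 methyl (±)-2-hydroxy-2-[4-(3-methylbut-2-en-1-yloxy)phenyl]acetate
Product: 7 methyl (±)-2-[2-formyl-6-methoxy-3,5-bis(methoxymethoxy)phenoxy]-2-[4-(3-methylbut-2-en-1-yloxy)phenyl]acetate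
Conditions: PPh3 (1.5 equiv), DIAD (1.5 equiv), THF, 0 °C → rt
Reagents that add atoms: none
Why: Mitsunobu etherification should form the future O1–C2 bond, since the acidic salicylaldehyde-type phenol of 4 (same local environment as o-vanillin) displaces the activated benzylic α-hydroxy ester of 6, which has no β-hydrogen to eliminate; the new stereocentre is racemic and is erased in step 6.

Step 6
Reactants: 7 methyl (±)-2-[2-formyl-6-methoxy-3,5-bis(methoxymethoxy)phenoxy]-2-[4-(3-methylbut-2-en-1-yloxy)phenyl]acetate
Product: 10 3-hydroxy-8-methoxy-5,7-bis(methoxymethoxy)-2-[4-(3-methylbut-2-en-1-yloxy)phenyl]-4H-chromen-4-one, via Breslow intermediate 8 (not isolated), via chromane-3,4-dione 9 (not isolated)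
Conditions: 3-benzyl-5-(2-hydroxyethyl)-4-methylthiazolium chloride (0.3 equiv), DBU (1.5 equiv), degassed THF (0.05 M), 60 °C, Ar, dark; then aq. NH4Cl
Reagents that add atoms: none
Why: Proposed new method: the thiazol-2-ylidene adds to the C4 aldehyde of 7 to form the Breslow intermediate 8, whose nucleophilic carbon attacks the ester carbonyl (future C3) held on the O1–C2 tether; collapse of the tetrahedral adduct expels methoxide and the carbene to leave the chromane-3,4-dione 9, which enolises to the 3-hydroxy-4-pyranone 10 and is trapped as its DBU salt, so the acylation is pulled forward as in a Dieckmann condensation. The closest known reaction types are the carbene-catalysed intramolecular crossed benzoin of keto-aldehydes and the intramolecular aldehyde–nitrile coupling of 2-(cyanomethoxy)benzaldehydes to 3-aminochromones, whereas acylation of a Breslow intermediate by a simple alkyl ester lacks close precedent. Ring C closes in a 6-exo-trig mode and the new C3–C4 bond joins two carbonyl carbons of like polarity. No stereocentre is created, since the racemic C2 centre of 7 becomes sp2 when 9 enolises. The step needs C-acylation to win over aldol addition of the acidic ester α-C–H to the aldehyde and over intermolecular benzoin: the aldol is a reversible 5-exo equilibrium that drains back to 7, the two ortho oxygen substituents block dimerisation of the aldehyde, and a small thiazolium carbene is chosen because that same di-ortho substitution slows carbene addition.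

Step 7
Reactants: 10 3-hydroxy-8-methoxy-5,7-bis(methoxymethoxy)-2-[4-(3-methylbut-2-en-1-yloxy)phenyl]-4H-chromen-4-one
Product: 11 3,5,7-trihydroxy-8-methoxy-2-[4-(3-methylbut-2-en-1-yloxy)phenyl]-4H-chromen-4-one (3,5,7-trihydroxy-8-methoxy-4'-prenyloxyflavone)
Conditions: HCl (about 1 M in MeOH), MeOH/THF, 0 °C → rt, monitored; then aq. NaHCO3
Reagents that add atoms: none
Why: Acid-catalysed acetal exchange (MOM cleavage) should free O5 and O7, because the peri 5-O-MOM and the vinylogous-acid 7-O-MOM acetals ionise through an oxocarbenium ion much faster than the aryl prenyl ether can ionise in cold dilute methanolic HCl.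

## Compound list

1 | 2,4,6-trihydroxybenzaldehyde | O=Cc1c(O)cc(O)cc1O | starting material
2 | 2-hydroxy-4,6-bis(methoxymethoxy)benzaldehyde | O=Cc1c(O)cc(OCOC)cc1OCOC | intermediate
3 | 2-hydroxy-3-iodo-4,6-bis(methoxymethoxy)benzaldehyde | O=Cc1c(O)c(I)c(OCOC)cc1OCOC | intermediate
4 | 2-hydroxy-3-methoxy-4,6-bis(methoxymethoxy)benzaldehyde | O=Cc1c(O)c(OC)c(OCOC)cc1OCOC | intermediate
5 | methyl (±)-2-hydroxy-2-(4-hydroxyphenyl)acetate (racemic) | COC(=O)C(O)c1ccc(O)cc1 | starting material
6 | methyl (±)-2-hydroxy-2-[4-(3-methylbut-2-en-1-yloxy)phenyl]acetate (racemic) | COC(=O)C(O)c1ccc(OCC=C(C)C)cc1 | intermediate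
7 | methyl (±)-2-[2-formyl-6-methoxy-3,5-bis(methoxymethoxy)phenoxy]-2-[4-(3-methylbut-2-en-1-yloxy)phenyl]acetate (racemic) | COC(=O)C(Oc1c(C=O)c(OCOC)cc(OCOC)c1OC)c1ccc(OCC=C(C)C)cc1 | intermediate
8 | Breslow intermediate: 3-benzyl-5-(2-hydroxyethyl)-4-methyl-2,3-dihydrothiazol-2-ylidene adduct of the aldehyde carbon of 7 (enaminol; racemic at the ether carbon, enol geometry not defined) | OC(=C1SC(CCO)=C(C)N1Cc1ccccc1)c1c(OCOC)cc(OCOC)c(OC)c1OC(C(=O)OC)c1ccc(OCC=C(C)C)cc1 | intermediate (not isolated)
9 | (±)-8-methoxy-5,7-bis(methoxymethoxy)-2-[4-(3-methylbut-2-en-1-yloxy)phenyl]chromane-3,4-dione (racemic) | COc1c(OCOC)cc(OCOC)c2C(=O)C(=O)C(c3ccc(OCC=C(C)C)cc3)Oc12 | intermediate (not isolated)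
10 | 3-hydroxy-8-methoxy-5,7-bis(methoxymethoxy)-2-[4-(3-methylbut-2-en-1-yloxy)phenyl]-4H-chromen-4-one | COc1c(OCOC)cc(OCOC)c2c(=O)c(O)c(-c3ccc(OCC=C(C)C)cc3)oc12 | intermediate
11 | 3,5,7-trihydroxy-8-methoxy-2-[4-(3-methylbut-2-en-1-yloxy)phenyl]-4H-chromen-4-one | COc1c(O)cc(O)c2c(=O)c(O)c(-c3ccc(OCC=C(C)C)cc3)oc12 | target

## Step count and risks

Total step count: 7. Longest linear sequence: 6 steps (steps 1, 2, 3, 5, 6, 7); step 4 is the side branch.

Steps most likely to fail:

Step 6 (Proposed new method). Carbene addition to the electron-rich, di-ortho-oxygenated aldehyde may be slow. The Breslow intermediate may also fail to attack the unactivated ester, so that the material idles in the reversible aldol manifold or is oxidised at the aldehyde by adventitious air. The fallback sets out from 4 and comes back at 10 by polarity-normal, known chemistry. Addition of MeMgBr (3 equiv, THF, 0 °C) to the aldehyde should give (±)-1-[2-hydroxy-3-methoxy-4,6-bis(methoxymethoxy)phenyl]ethan-1-ol F1. MnO2 (CH2Cl2, rt) should oxidise this benzylic alcohol to 1-[2-hydroxy-3-methoxy-4,6-bis(methoxymethoxy)phenyl]ethan-1-one F2. Claisen–Schmidt condensation of F2 with commercial 4-(3-methylbut-2-en-1-yloxy)benzaldehyde (KOH, EtOH, rt) should give (E)-1-[2-hydroxy-3-methoxy-4,6-bis(methoxymethoxy)phenyl]-3-[4-(3-methylbut-2-en-1-yloxy)phenyl]prop-2-en-1-one F3. Algar–Flynn–Oyamada oxidative cyclisation of F3 (30% H2O2, NaOH, MeOH, 0 °C → rt), in which the nucleophilic hydroperoxide leaves the isolated prenyl alkene alone, should then deliver 10. Compounds 5–7 are not needed in this variant.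

Step 3. Protodeiodination may outrun C–O bond formation at the carbon flanked by the phenoxide and a MOM ether, which would return 2. The fallback sets out from 3 and comes back at 4, and it inverts the polarity at that carbon. Miyaura borylation (B2pin2, PdCl2(dppf), KOAc, dioxane, 80 °C) should give 2-hydroxy-4,6-bis(methoxymethoxy)-3-(4,4,5,5-tetramethyl-1,3,2-dioxaborolan-2-yl)benzaldehyde F4. Oxidation with trimethylamine N-oxide (THF, 60 °C, then aqueous work-up) avoids peroxide and hence Dakin oxidation of the salicylaldehyde, and should give 2,3-dihydroxy-4,6-bis(methoxymethoxy)benzaldehyde F5. Formation of the dianion (NaH, 2.1 equiv, DMSO) and addition of MeI (1.0 equiv) should methylate the more nucleophilic, non-chelated 3-oxide and give 4.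

Step 5. The hindered, internally hydrogen-bonded phenol may attack the alkoxyphosphonium ion too slowly, so that the hydrazide anion is alkylated instead. The fallback sets out from 6 and comes back at 7, replacing the redox condensation by a pre-formed electrophile and a phenoxide nucleophile. MsCl and Et3N (CH2Cl2, −10 °C) should give methyl (±)-2-(methylsulfonyloxy)-2-[4-(3-methylbut-2-en-1-yloxy)phenyl]acetate F6. SN2 displacement of the mesylate by the potassium phenoxide of 4 (K2CO3, DMF, rt) should then give 7.

Further compounds

F1 | step 6 | (±)-1-[2-hydroxy-3-methoxy-4,6-bis(methoxymethoxy)phenyl]ethan-1-ol | CC(O)c1c(O)c(OC)c(OCOC)cc1OCOC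
F2 | step 6 | 1-[2-hydroxy-3-methoxy-4,6-bis(methoxymethoxy)phenyl]ethan-1-one | CC(=O)c1c(O)c(OC)c(OCOC)cc1OCOC
F3 | step 6 | (E)-1-[2-hydroxy-3-methoxy-4,6-bis(methoxymethoxy)phenyl]-3-[4-(3-methylbut-2-en-1-yloxy)phenyl]prop-2-en-1-one | O=C(/C=C/c1ccc(OCC=C(C)C)cc1)c1c(O)c(OC)c(OCOC)cc1OCOC
F4 | step 3 | 2-hydroxy-4,6-bis(methoxymethoxy)-3-(4,4,5,5-tetramethyl-1,3,2-dioxaborolan-2-yl)benzaldehyde | O=Cc1c(O)c(B2OC(C)(C)C(C)(C)O2)c(OCOC)cc1OCOC
F5 | step 3 | 2,3-dihydroxy-4,6-bis(methoxymethoxy)benzaldehyde | O=Cc1c(O)c(O)c(OCOC)cc1OCOC
F6 | step 5 | methyl (±)-2-(methylsulfonyloxy)-2-[4-(3-methylbut-2-en-1-yloxy)phenyl]acetate | COC(=O)C(OS(C)(=O)=O)c1ccc(OCC=C(C)C)cc1
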